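**Remarks on the chemistry (assumptions)**

- Locants C7, C8, C9 and C7', C8', C9' are lignan locants; Ar1 = 4-hydroxy-3-methoxyphenyl, Ar2 = 3,4-dimethoxyphenyl. The target is read as (7S,8R,7'R,8'S): a cis-fused bicycle with both aryl groups on the convex face and Ar1 cis to the acetoxy group.
- The structures of the key-step precursor and product were checked against this configuration and are consistent with it. The (S)-configured auxiliary delivers (7S,8R) through the normal syn-aldol sense, so no structure needed correction.
- Assumption: the carbinol centre C7' formed in step 8 is carried as a mixture of epimers (left undefined in the SMILES of 15 and 16), because step 10 passes through the benzylic cation.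
- The phenol is carried as an allyl ether, not a benzyl ether, because hydrogenolysis would also threaten the two benzylic C–O bonds of the bicycle.
- Compound 2 is also a catalogue compound; if it is bought, step 1 falls away.

## Structural features

The target is a furofuran lignan: two tetrahydrofuran rings cis-fused through the C8–C8' bond (a 3,7-dioxabicyclo[3.3.0]octane). Ring A is O–C7'(Ar1)–C8'(OAc)–C8–C9 and ring B is O–C7(Ar2)–C8–C8'–C9'. Four contiguous stereocentres (7S, 8R, 8'S, 7'R) lie along the chain C7–C8–C8'–C7'; Ar2 is trans to C9 on ring B and Ar1 is cis to the acetoxy group on ring A. The two electron-rich benzylic ether bonds (C7–O and C7'–O) ionise in acid and are open to hydrogenolysis, the tertiary acetate is base-labile, and the phenol must be told apart from the tertiary alcohol when the acetate is installed. The main difficulty is C8', a fully substituted carbinol carbon at the ring fusion between the C8 methine and the benzylic C7'; it cannot be corrected later by epimerisation. The second difficulty is C7', whose aryl group must end up cis to the oxygen on C8'. The key step exploits the fact that C8' carries one oxygen and two oxygenated one-carbon arms (C9' of ring B and C7' of ring A), which is the substitution pattern of C3 of a 3-oxygenated oxetane. With the C7 hydroxyl two atoms away, opening one oxetane CH2 forms the O–C9' bond of ring B and frees the other CH2 as the C7' alcohol.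

## Logic of the disconnections

**20 to 19.** The phenolic O–allyl bond is cut. The phenol has to be masked through the aryl-metal step and through acetylation of the tertiary alcohol, and an allyl ether comes off with zerovalent palladium under neutral conditions. The gain is that acetylation becomes a one-hydroxyl problem. The forward step must leave the tertiary acetate and both benzylic ethers untouched.

**19 to 18 to 17.** The acetate C–O bond and then the O–Si bond are cut. An acetate would not survive the organomagnesium and hydride steps, whereas a silyl ether does, so the C8' oxygen travels as one robust group from step 3 to step 11. The forward steps need fluoride desilylation and acylation of a hindered tertiary alcohol without acid, which would endanger C7 and C7'.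

**17 to 16.** The C7'–O bond of ring A is cut. It is the bond an electron-rich benzylic cation makes most readily, and cutting it removes ring A and makes the C7' configuration of the precursor irrelevant. The bicycle becomes a monocyclic diol and both C7' epimers become usable. The forward closure must run under kinetic control with the aryl group cis to the C8' oxygen, in acid mild enough to spare the C7–O bond.

**16 to 15 to 11 and 13.** C9 is returned to the acyl level, then the C7'–aryl bond is cut. Keeping C9 as the imide retains the auxiliary until its work is done, and the C7'–aryl bond is the convergent junction with the second arene. The molecule falls into an aldehyde and a simple aryl bromide. The aryl metal must take the aldehyde in preference to the imide, and hydride must then cleave the exocyclic acyl–nitrogen bond.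

**11 to 10.** Only the oxidation level of C7' changes. The primary alcohol freed by the key step is neopentyl-like and has no α-hydrogen, so oxidation cannot epimerise anything. The demand is a neutral oxidant.

**10 to 9.** The O–C9' bond of ring B is cut and the C7' oxygen is reconnected to C9'. This regenerates an oxetane in which C8' is no longer stereogenic, so the quaternary carbinol is exchanged for a symmetric four-membered ring. One ring and one stereocentre disappear, and the C8' problem becomes a choice between two CH2 groups. The forward step must make the C7 hydroxyl open the CH2 that leaves the siloxy group trans to the C8 acyl group, without ionising C7 and without lactonisation of the freed alcohol.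

**9 to 6 and 7.** The C7–C8 bond is cut. The hydroxyl and the oxetanyl branch are syn, which is the retron of an auxiliary-controlled syn-aldol that fixes both centres absolutely. Ring B's carbons then come from three small pieces. The forward step requires Z-enolisation of a hindered imide next to a Lewis-basic oxetane.

**6 to 5 to 2 and 3.** The O–Si bond and then the C8–C8' bond are cut. The tertiary carbinol β to the imide carbonyl is an acetate-aldol retron on a symmetric ketone, so no stereochemistry is involved. The forward addition needs a cold quench to avoid retro-aldol and attack of the alkoxide on the auxiliary.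

**2 to 1, and 13 to 12.** The N–acyl bond and the aryl O–allyl bond are cut, which leads to commercial materials. Both forward steps are routine.

## Other disconnections considered

Alternative 1: The cut is through both benzylic C–O bonds (C7–O of ring B, C7'–O of ring A), unravelling the bicycle to the acyclic pentaol A1. In the forward sense acid ionises both benzylic carbinols; the C9' hydroxyl captures the C7 cation and the C9 hydroxyl captures the C7' cation, giving the deacetyl compound A2.
- In favour: two rings and two C–O bonds form in one operation, four-membered alternatives are excluded by ring size, and only C8 and C8' of A1 need to be defined. The phenol can stay free, since its benzylic cation is a quinone methide.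
- Equal or better: on ring-forming economy it is better than the chosen plan. For C7' it relies on the same cation capture as step 10, so it is equal on that point.
- Against: C7 and C7' are both left to kinetic face selection in one pot, whereas the chosen plan fixes C7 by the aldol. A1 has five free hydroxyls, including a vicinal tertiary/benzylic diol prone to pinacol-type shift and a C7 cation that can eliminate toward C8. Making A1 as one C8/C8' diastereomer (a quaternary carbinol next to a methine in an open chain) moves the central difficulty without removing it. After A2 the tertiary alcohol must be acetylated beside a free phenol, which costs extra steps.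
- Comparison: the same ring bonds are made late in both plans. Mechanistically it is two SN1 closures against one strain-release SN2 and one SN1. The end game is shorter but the front end is longer and less certain.

Alternative 2: The cut removes the ring A oxygen (retro-Baeyer–Villiger) and then the C8–C9 and C7'–C8' bonds of a cyclobutanone, leading to the ring B silyl enol ether A3 and the arylketene A4. In the forward sense A4 adds across C8=C8' of A3 to give the cyclobutanone A5. Oxygen insertion then gives the lactone A6, which must be reduced to the cyclic ether.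
- In favour: two C–C bonds and three stereocentres (C8, C8', C7') form in one step. The suprafacial addition guarantees the cis fusion, and the regiochemistry is reliable in both the cycloaddition (nucleophilic C8 to the ketene carbonyl carbon) and the insertion (benzylic C7' migrates with retention).
- Equal or better: it is more convergent and better in C–C bond economy than the chosen plan. Face selection anti to the C7 aryl group should be as dependable as the aldol is for the C7/C8 relation.
- Against: monosubstituted arylketenes dimerise readily and are weak partners for silyl enol ethers. The ketene substituent normally ends on the concave face, so the exo aryl of A5 would depend on a later epimerisation. A3 requires enolisation toward C8 in competition with the more acidic C9' position, and an independent enantioselective entry to C7. A peracid has to be used beside two electron-rich arenes, and converting A6 to the ether with a Lewis-acidic silane threatens the benzylic ethers.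
- Comparison: the step count is comparable. The chosen plan forms only C–O bonds under mild acid and takes its absolute configuration from a standard auxiliary.

Alternative 3: The cut is the C7'–C8' bond, leading to the ring B ketone A7, which carries the Ar1-methyl ether on C9. In the forward sense irradiation excites the ketone, its oxygen abstracts a hydrogen from the ether CH2 (C7') through a seven-membered transition state, and the 1,5-biradical collapses to the tertiary alcohol A8.
- In favour: ring A, the C7'–C8' bond, the tertiary hydroxyl and two stereocentres arise in one reagent-free step. A7 is simple, and its enolisable C8 centre is thermodynamically biased trans to the aryl group. The tactic is known for hydroxylated furofurans.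
- Equal or better: on step count it is clearly better than the chosen plan. On the cis fusion it is equal, since that is automatic.
- Against: α-cleavage of the α-alkoxy ketone, photoreduction and back hydrogen transfer compete. Two electron-rich arenes absorb and can quench the excited ketone. The configurations of C7' and C8' are decided in the biradical collapse with no handle for tuning, and dilute photochemistry limits throughput.
- Comparison: the chosen plan sets C8' in a ground-state, catalyst-tunable step and C7' in a separate step that has a stereospecific fallback, at the cost of a longer sequence.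

Key step: step 5

## Route

Step 1
Reactants: 1 (S)-4-benzyl-1,3-oxazolidin-2-one
Product: 2 (S)-3-acetyl-4-benzyl-1,3-oxazolidin-2-one
Conditions: Ac2O, Et3N, 4-dimethylaminopyridine (cat.), CH2Cl2, rt
Reagents that add atoms: acetic anhydride, CC(=O)OC(C)=O
Why: Nucleophile-catalysed N-acylation of the carbamate nitrogen by the anhydride; the C4 stereocentre of the auxiliary is not involved.

Step 2
Reactants: 2 (S)-3-acetyl-4-benzyl-1,3-oxazolidin-2-one; 3 oxetan-3-one
Product: 5 (S)-4-benzyl-3-[2-(3-hydroxyoxetan-3-yl)acetyl]-1,3-oxazolidin-2-one, via lithium enolate 4 (not isolated)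
Conditions: LiN(SiMe3)2, THF, −78 °C; then 3, −78 °C; aq NH4Cl at −78 °C
Reagents that add atoms: none
Why: Acetate-type aldol addition of the lithium enolate to a strained, highly electrophilic ketone; the cold quench should prevent retro-aldol and attack of the tertiary alkoxide on the carbamate carbonyl. No stereocentre arises because the ketone is symmetric.

Step 3
Reactants: 5 (S)-4-benzyl-3-[2-(3-hydroxyoxetan-3-yl)acetyl]-1,3-oxazolidin-2-one
Product: 6 (S)-4-benzyl-3-{2-[3-(tert-butyldimethylsilyloxy)oxetan-3-yl]acetyl}-1,3-oxazolidin-2-one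
Conditions: TBSOTf, 2,6-lutidine, CH2Cl2, −78 → 0 °C
Reagents that add atoms: tert-butyldimethylsilyl trifluoromethanesulfonate, CC(C)(C)[Si](C)(C)OS(=O)(=O)C(F)(F)F
Why: Silyl triflate silylation of a tertiary alcohol with a hindered base; it blocks retro-aldol and keeps the tertiary oxygen from acting as a nucleophile or boron ligand later.

Step 4
Reactants: 6 (S)-4-benzyl-3-{2-[3-(tert-butyldimethylsilyloxy)oxetan-3-yl]acetyl}-1,3-oxazolidin-2-one; 7 3,4-dimethoxybenzaldehyde (veratraldehyde)
Product: 9 (S)-4-benzyl-3-{(2R,3S)-2-[3-(tert-butyldimethylsilyloxy)oxetan-3-yl]-3-(3,4-dimethoxyphenyl)-3-hydroxypropanoyl}-1,3-oxazolidin-2-one, via Z-dibutylboron enolate 8 (not isolated)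
Conditions: Bu2BOTf, i-Pr2NEt, CH2Cl2, 0 °C; then 7, −78 → 0 °C; pH 7 buffer, MeOH, H2O2, 0 °C
Reagents that add atoms: none
Why: Evans syn-aldol through the Z-boron enolate and a chair Zimmerman–Traxler transition state; with the auxiliary carbonyl dipole opposed to the enolate C–O bond the aldehyde adds on the face away from the benzyl group, which sets C8 (R) and C7 (S) in the syn relation. The amine is present in excess so that free boron triflate does not dwell on the oxetane oxygen.

Step 5
Reactants: 9 (S)-4-benzyl-3-{(2R,3S)-2-[3-(tert-butyldimethylsilyloxy)oxetan-3-yl]-3-(3,4-dimethoxyphenyl)-3-hydroxypropanoyl}-1,3-oxazolidin-2-one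
Product: 10 (S)-4-benzyl-3-{[(2S,3R,4R)-4-(tert-butyldimethylsilyloxy)-2-(3,4-dimethoxyphenyl)-4-(hydroxymethyl)oxolan-3-yl]carbonyl}-1,3-oxazolidin-2-one
Conditions: 3,3'-bis(2,4,6-triisopropylphenyl)-1,1'-binaphthyl-2,2'-diyl hydrogen phosphate (10 mol %, enantiomer matched to 9), PhMe, 4 Å MS, 25 → 40 °C
Reagents that add atoms: none
Why: The phosphoric acid hydrogen-bonds to the oxetane oxygen while its P=O accepts the C7 hydroxyl proton, and the C7 oxygen displaces the oxetane oxygen at one CH2 in an SN2 step driven by release of roughly 25 kcal/mol of ring strain. This is the known acid-catalysed intramolecular opening of 3,3-disubstituted oxetanes by a pendant alcohol to give tetrahydrofurans. Ring B closes in the 5-exo-tet mode (O–C7–C8–C8'–C9', the breaking C9'–O bond lying outside the new ring), which forms the O–C9' bond and frees the other arm as the C7' primary alcohol; C7 and C8 are not touched and keep their aldol-derived configuration. C8' becomes a stereocentre through the choice between its two diastereotopic CH2 groups, and the controlling element is the C8 stereocentre: attack on the CH2 that leaves the siloxy group trans to the C8 acyl group gives the all-trans array aryl/acyl/siloxy around ring B and avoids a nearly eclipsed siloxy–imide contact in the envelope transition state. The enantiomer of the chiral acid that matches this substrate bias reinforces it; diphenyl phosphate and the antipodal acid serve as the controls that identify the matched case. Chemoselectivity rests on the C7 hydroxyl being the only good nucleophile placed for a five-membered closure, since the tertiary oxygen is silylated and the imide carbonyl is a poor nucleophile. The weak acid in an apolar solvent is chosen so that the benzylic C7–O bond does not ionise and the freed alcohol, which sits cis to the imide, does not lactonise before step 6.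

Step 6
Reactants: 10 (S)-4-benzyl-3-{[(2S,3R,4R)-4-(tert-butyldimethylsilyloxy)-2-(3,4-dimethoxyphenyl)-4-(hydroxymethyl)oxolan-3-yl]carbonyl}-1,3-oxazolidin-2-one
Product: 11 (S)-4-benzyl-3-{[(2S,3R,4S)-4-(tert-butyldimethylsilyloxy)-2-(3,4-dimethoxyphenyl)-4-formyloxolan-3-yl]carbonyl}-1,3-oxazolidin-2-one
Conditions: Dess–Martin periodinane, pyridine, CH2Cl2, 0 °C → rt (crude 10 used directly)
Reagents that add atoms: none
Why: Dess–Martin oxidation of the only free hydroxyl to the aldehyde under near-neutral conditions; the aldehyde carbon sits on the quaternary C8', so there is no α-hydrogen to epimerise, and removing the alcohol ends the lactonisation risk.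

Step 7
Reactants: 12 4-bromo-2-methoxyphenol
Product: 13 1-(allyloxy)-4-bromo-2-methoxybenzene
Conditions: allyl bromide, K2CO3, acetone, reflux
Reagents that add atoms: allyl bromide, C=CCBr
Why: Williamson O-alkylation of the phenoxide; the allyl ether tolerates magnesium insertion, hydride, mild acid, fluoride and acylation.

Step 8
Reactants: 11 (S)-4-benzyl-3-{[(2S,3R,4S)-4-(tert-butyldimethylsilyloxy)-2-(3,4-dimethoxyphenyl)-4-formyloxolan-3-yl]carbonyl}-1,3-oxazolidin-2-one; 13 1-(allyloxy)-4-bromo-2-methoxybenzene
Product: 15 (S)-4-benzyl-3-{[(2S,3R,4S)-4-{[4-(allyloxy)-3-methoxyphenyl](hydroxy)methyl}-4-(tert-butyldimethylsilyloxy)-2-(3,4-dimethoxyphenyl)oxolan-3-yl]carbonyl}-1,3-oxazolidin-2-one (both C7' epimers), via arylmagnesium bromide 14 (not isolated)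
Conditions: 13, Mg, THF, 40 °C; then 11, THF, −78 °C; aq NH4Cl at −78 °C
Reagents that add atoms: none
Why: Grignard addition to the aldehyde, which at −78 °C should be far faster than attack on the hindered imide; the C7' configuration is not controlled and is not needed. Any alkoxide that closes onto the imide gives a γ-lactone that step 9 reduces to the same diol.

Step 9
Reactants: 15 (S)-4-benzyl-3-{[(2S,3R,4S)-4-{[4-(allyloxy)-3-methoxyphenyl](hydroxy)methyl}-4-(tert-butyldimethylsilyloxy)-2-(3,4-dimethoxyphenyl)oxolan-3-yl]carbonyl}-1,3-oxazolidin-2-one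
Product: 16 (2S,3R,4S)-4-{[4-(allyloxy)-3-methoxyphenyl](hydroxy)methyl}-4-(tert-butyldimethylsilyloxy)-2-(3,4-dimethoxyphenyl)-3-(hydroxymethyl)oxolane (both C7' epimers)
Conditions: LiBH4, MeOH (1 equiv), THF, 0 °C
Reagents that add atoms: none
Why: Reductive cleavage of the exocyclic acyl–nitrogen bond gives the C9 primary alcohol and releases the auxiliary for recovery; silyl ether, allyl ether and the benzylic ether of ring B are inert to borohydride.

Step 10
Reactants: 16 (2S,3R,4S)-4-{[4-(allyloxy)-3-methoxyphenyl](hydroxy)methyl}-4-(tert-butyldimethylsilyloxy)-2-(3,4-dimethoxyphenyl)-3-(hydroxymethyl)oxolane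
Product: 17 (1S,2R,5R,6S)-2-[4-(allyloxy)-3-methoxyphenyl]-1-(tert-butyldimethylsilyloxy)-6-(3,4-dimethoxyphenyl)-3,7-dioxabicyclo[3.3.0]octane
Conditions: (+)-camphor-10-sulfonic acid (10 mol %), CH2Cl2, 4 Å MS, 0 °C
Reagents that add atoms: none
Why: SN1 benzylic etherification: acid ionises either carbinol epimer to the same p-alkoxybenzyl cation, which the C9 hydroxyl traps to close ring A. With the C8'–O bond in the plane of the cation (the poorest σ-donor and the smallest flanking group, hence least allylic 1,3-strain with the ortho C–H) and attack from the C8 side, the aryl group should come out cis to the C8' oxygen, i.e. C7' (R).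

Step 11
Reactants: 17 (1S,2R,5R,6S)-2-[4-(allyloxy)-3-methoxyphenyl]-1-(tert-butyldimethylsilyloxy)-6-(3,4-dimethoxyphenyl)-3,7-dioxabicyclo[3.3.0]octane
Product: 18 (1S,2R,5R,6S)-2-[4-(allyloxy)-3-methoxyphenyl]-6-(3,4-dimethoxyphenyl)-3,7-dioxabicyclo[3.3.0]octan-1-ol
Conditions: Bu4NF, THF, rt → 45 °C
Reagents that add atoms: none
Why: Fluoride cleavage of the tertiary silyl ether; the basic, non-acidic conditions leave both benzylic ethers and the allyl ether untouched.

Step 12
Reactants: 18 (1S,2R,5R,6S)-2-[4-(allyloxy)-3-methoxyphenyl]-6-(3,4-dimethoxyphenyl)-3,7-dioxabicyclo[3.3.0]octan-1-ol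
Product: 19 (1S,2R,5R,6S)-2-[4-(allyloxy)-3-methoxyphenyl]-6-(3,4-dimethoxyphenyl)-3,7-dioxabicyclo[3.3.0]octan-1-yl acetate
Conditions: Ac2O, Et3N, 4-dimethylaminopyridine, CH2Cl2, 40 °C
Reagents that add atoms: acetic anhydride, CC(=O)OC(C)=O
Why: Nucleophile-catalysed acetylation of the only free hydroxyl, a tertiary alcohol on the convex face; the base-mediated conditions avoid acid that could ionise C7 or C7'.

Step 13
Reactants: 19 (1S,2R,5R,6S)-2-[4-(allyloxy)-3-methoxyphenyl]-6-(3,4-dimethoxyphenyl)-3,7-dioxabicyclo[3.3.0]octan-1-yl acetate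
Product: 20 (1S,2R,5R,6S)-6-(3,4-dimethoxyphenyl)-2-(4-hydroxy-3-methoxyphenyl)-3,7-dioxabicyclo[3.3.0]octan-1-yl acetate (CNP0107105.1)
Conditions: Pd(PPh3)4 (5 mol %), morpholine, THF, rt
Reagents that add atoms: none
Why: Tsuji–Trost deallylation: zerovalent palladium ionises the aryl allyl ether to a π-allyl complex, which morpholine intercepts, freeing the phenol under neutral conditions that spare the tertiary acetate and the benzylic C–O bonds.

## Compound list

1 | (S)-4-benzyl-1,3-oxazolidin-2-one | O=C1N[C@@H](Cc2ccccc2)CO1 | starting material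
2 | (S)-3-acetyl-4-benzyl-1,3-oxazolidin-2-one | CC(=O)N1[C@@H](Cc2ccccc2)COC1=O | intermediate
3 | oxetan-3-one | O=C1COC1 | starting material
4 | lithium enolate of 2 | C=C(O[Li])N1[C@@H](Cc2ccccc2)COC1=O | intermediate (not isolated)
5 | (S)-4-benzyl-3-[2-(3-hydroxyoxetan-3-yl)acetyl]-1,3-oxazolidin-2-one | OC1(CC(=O)N2[C@@H](Cc3ccccc3)COC2=O)COC1 | intermediate
6 | (S)-4-benzyl-3-{2-[3-(tert-butyldimethylsilyloxy)oxetan-3-yl]acetyl}-1,3-oxazolidin-2-one | CC(C)(C)[Si](C)(C)OC1(CC(=O)N2[C@@H](Cc3ccccc3)COC2=O)COC1 | intermediate
7 | 3,4-dimethoxybenzaldehyde (veratraldehyde) | COc1ccc(C=O)cc1OC | starting material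
8 | Z-dibutylboron enolate of 6 | CCCCB(CCCC)O/C(=C\C1(O[Si](C)(C)C(C)(C)C)COC1)N1[C@@H](Cc2ccccc2)COC1=O | intermediate (not isolated)
9 | (S)-4-benzyl-3-{(2R,3S)-2-[3-(tert-butyldimethylsilyloxy)oxetan-3-yl]-3-(3,4-dimethoxyphenyl)-3-hydroxypropanoyl}-1,3-oxazolidin-2-one (syn-aldol adduct, 7S,8R) | O=C1OC[C@H](Cc2ccccc2)N1C(=O)[C@H]([C@H](O)c3ccc(OC)c(OC)c3)C4(O[Si](C)(C)C(C)(C)C)COC4 | intermediate
10 | (S)-4-benzyl-3-{[(2S,3R,4R)-4-(tert-butyldimethylsilyloxy)-2-(3,4-dimethoxyphenyl)-4-(hydroxymethyl)oxolan-3-yl]carbonyl}-1,3-oxazolidin-2-one (ring B; siloxy trans to acyl, CH2OH cis to acyl) | COc1ccc([C@H]2OC[C@](O[Si](C)(C)C(C)(C)C)(CO)[C@@H]2C(=O)N3[C@@H](Cc4ccccc4)COC3=O)cc1OC | intermediate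
11 | (S)-4-benzyl-3-{[(2S,3R,4S)-4-(tert-butyldimethylsilyloxy)-2-(3,4-dimethoxyphenyl)-4-formyloxolan-3-yl]carbonyl}-1,3-oxazolidin-2-one | COc1ccc([C@H]2OC[C@](O[Si](C)(C)C(C)(C)C)(C=O)[C@@H]2C(=O)N3[C@@H](Cc4ccccc4)COC3=O)cc1OC | intermediate
12 | 4-bromo-2-methoxyphenol | COc1cc(Br)ccc1O | starting material
13 | 1-(allyloxy)-4-bromo-2-methoxybenzene | C=CCOc1ccc(Br)cc1OC | intermediate
14 | [4-(allyloxy)-3-methoxyphenyl]magnesium bromide | C=CCOc1ccc([Mg]Br)cc1OC | intermediate (not isolated)
15 | (S)-4-benzyl-3-{[(2S,3R,4S)-4-{[4-(allyloxy)-3-methoxyphenyl](hydroxy)methyl}-4-(tert-butyldimethylsilyloxy)-2-(3,4-dimethoxyphenyl)oxolan-3-yl]carbonyl}-1,3-oxazolidin-2-one, both C7' epimers | COc1ccc([C@H]2OC[C@](O[Si](C)(C)C(C)(C)C)(C(O)c3ccc(OCC=C)c(OC)c3)[C@@H]2C(=O)N3[C@@H](Cc4ccccc4)COC3=O)cc1OC | intermediate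
16 | (2S,3R,4S)-4-{[4-(allyloxy)-3-methoxyphenyl](hydroxy)methyl}-4-(tert-butyldimethylsilyloxy)-2-(3,4-dimethoxyphenyl)-3-(hydroxymethyl)oxolane, both C7' epimers | COc1ccc([C@H]2OC[C@](O[Si](C)(C)C(C)(C)C)(C(O)c3ccc(OCC=C)c(OC)c3)[C@@H]2CO)cc1OC | intermediate
17 | (1S,2R,5R,6S)-2-[4-(allyloxy)-3-methoxyphenyl]-1-(tert-butyldimethylsilyloxy)-6-(3,4-dimethoxyphenyl)-3,7-dioxabicyclo[3.3.0]octane | COc1cc([C@H]2OC[C@@H]3[C@@H](c4ccc(OC)c(OC)c4)OC[C@]23O[Si](C)(C)C(C)(C)C)ccc1OCC=C | intermediate
18 | (1S,2R,5R,6S)-2-[4-(allyloxy)-3-methoxyphenyl]-6-(3,4-dimethoxyphenyl)-3,7-dioxabicyclo[3.3.0]octan-1-ol | COc1cc([C@H]2OC[C@@H]3[C@@H](c4ccc(OC)c(OC)c4)OC[C@]23O)ccc1OCC=C | intermediate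
19 | (1S,2R,5R,6S)-2-[4-(allyloxy)-3-methoxyphenyl]-6-(3,4-dimethoxyphenyl)-3,7-dioxabicyclo[3.3.0]octan-1-yl acetate | COc1cc([C@H]2OC[C@@H]3[C@@H](c4ccc(OC)c(OC)c4)OC[C@]23OC(C)=O)ccc1OCC=C | intermediate
20 | (1S,2R,5R,6S)-6-(3,4-dimethoxyphenyl)-2-(4-hydroxy-3-methoxyphenyl)-3,7-dioxabicyclo[3.3.0]octan-1-yl acetate; lignan locants (7S,8R,7'R,8'S) | COc1cc([C@H]2OC[C@@H]3[C@@H](c4ccc(OC)c(OC)c4)OC[C@]23OC(C)=O)ccc1O | target

## Step count and least certain steps

Total: 13 steps. Longest linear sequence: 12 steps (1 → 2 → 5 → 6 → 9 → 10 → 11 → 15 → 16 → 17 → 18 → 19 → 20); the side branch 12 → 13 is one step.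

**Step 5 (key step).**
- What may go wrong: poor discrimination between the two CH2 groups, because the energy gap between the two reactive rotamers about C8–C8' may be small. The freed alcohol may lactonise onto the cis imide with loss of the auxiliary, and the benzylic C7–O bond may ionise if the acid is too strong.
- Fallback: substrate-controlled dihydroxylation of an exocyclic alkene; it sets out from 10, taken as the mixture with its C8' epimer F1, and comes back at 11. The mixture is converted with I2, PPh3 and imidazole (PhMe, 80 °C) into the neopentyl iodides F2. Zinc dust (NH4Cl, EtOH, 60 °C) then inserts into the C–I bond and expels the β-siloxy group in a Boord-type reductive elimination, so both epimers converge on the 4-methyleneoxolane F3. OsO4 (cat.) with N-methylmorpholine N-oxide should add to the alkene face anti to the adjacent C8 acyl group and give the diol F4 with the tertiary hydroxyl trans to the acyl group. Oxidation of the primary hydroxyl (2,2,6,6-tetramethylpiperidin-1-oxyl, PhI(OAc)2) gives the hydroxy aldehyde F5, and TBSOTf/2,6-lutidine returns 11.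

**Step 4.**
- What may go wrong: sluggish enolisation at the neopentyl-type CH2, opening of the Lewis-basic oxetane by the boron triflate, and β-elimination of the siloxy group from the enolate.
- Fallback: chelation-controlled acylation followed by chelation-controlled reduction in the antipodal auxiliary series, which avoids boron triflate; it sets out from 3 and comes back at 16. (R)-3-Acetyl-4-benzyl-1,3-oxazolidin-2-one F6 (purchased) is added to 3 as in step 2 to give the tertiary alcohol F7, which is silylated as in step 3 to the silyl ether F8. The chelated lithium Z-enolate of F8 (LiN(SiMe3)2, THF, −78 °C) is acylated with 3,4-dimethoxybenzoyl chloride on the face away from the benzyl group to give the β-keto imide F9, which has the required C8 configuration. Zn(BH4)2 (Et2O/CH2Cl2, −20 °C) then reduces it through the dicarbonyl chelate to the syn-hydroxy imide F10. F10 differs from 9 only at the auxiliary centre and is taken through the conditions of steps 5, 6 and 8: first to the ring B alcohol F11, then the aldehyde F12, then the carbinol F13. LiBH4 as in step 9 removes the auxiliary and gives 16. The matched enantiomer of the phosphoric acid has to be determined afresh for this series.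

**Step 10.**
- What may go wrong: loss of facial control in the capture of the cation (the equilibrium preference between exo and endo aryl is small in this ring system, so the result depends on kinetic control), ionisation of the C7–O bond of ring B with epimerisation, and a semipinacol shift of the β-siloxy cation.
- Fallback: a stereospecific closure that never ionises C7'; it sets out from 15 and comes back at 17. Dess–Martin oxidation converges both epimers on the aryl ketone F14. LiBH4 (THF, −78 → 0 °C) reduces the ketone under Felkin–Anh control (siloxy group anti to the incoming hydride, which passes the smaller C9' methylene) and also cleaves the imide, giving the (7'R)-diol F15. The primary hydroxyl is sulfonylated selectively (TsCl, pyridine, 0 °C) to the tosylate F16. NaH in THF then closes ring A by Williamson displacement at C9 (5-exo-tet), with the C7' configuration retained, to give 17.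

**Step 8.**
- What may go wrong: competing attack of the Grignard reagent on the imide carbonyl, deprotonation at C8 followed by β-elimination of the siloxy or ring oxygen, and incomplete addition to the hindered aldehyde.
- Fallback: a Nozaki–Hiyama–Kishi arylation, whose organochromium reagent is non-basic and aldehyde-selective; it sets out from 11 and 13 and comes back at 15. The Grignard reagent 14 made from 13 is quenched with I2 (THF, 0 °C) to give 1-(allyloxy)-4-iodo-2-methoxybenzene F17. F17 and 11 are then combined with CrCl2 and NiCl2 (cat.) in DMF at rt; the aryl halide is activated by nickel, transferred to chromium, and added to the aldehyde by the resulting arylchromium species in the presence of the imide to give 15.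

## Further compounds

F1 | step 5 | (S)-4-benzyl-3-{[(2S,3R,4S)-4-(tert-butyldimethylsilyloxy)-2-(3,4-dimethoxyphenyl)-4-(hydroxymethyl)oxolan-3-yl]carbonyl}-1,3-oxazolidin-2-one (C8' epimer of 10) | COc1ccc([C@H]2OC[C@@](O[Si](C)(C)C(C)(C)C)(CO)[C@@H]2C(=O)N3[C@@H](Cc4ccccc4)COC3=O)cc1OC
F2 | step 5 | (S)-4-benzyl-3-{[(2S,3R)-4-(tert-butyldimethylsilyloxy)-2-(3,4-dimethoxyphenyl)-4-(iodomethyl)oxolan-3-yl]carbonyl}-1,3-oxazolidin-2-one, both C8' epimers | COc1ccc([C@H]2OCC(O[Si](C)(C)C(C)(C)C)(CI)[C@@H]2C(=O)N3[C@@H](Cc4ccccc4)COC3=O)cc1OC
F3 | step 5 | (S)-4-benzyl-3-{[(2S,3S)-2-(3,4-dimethoxyphenyl)-4-methylideneoxolan-3-yl]carbonyl}-1,3-oxazolidin-2-one | COc1ccc([C@H]2OCC(=C)[C@@H]2C(=O)N3[C@@H](Cc4ccccc4)COC3=O)cc1OC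
F4 | step 5 | (S)-4-benzyl-3-{[(2S,3R,4R)-2-(3,4-dimethoxyphenyl)-4-hydroxy-4-(hydroxymethyl)oxolan-3-yl]carbonyl}-1,3-oxazolidin-2-one (tertiary hydroxyl trans to acyl) | COc1ccc([C@H]2OC[C@](O)(CO)[C@@H]2C(=O)N3[C@@H](Cc4ccccc4)COC3=O)cc1OC
F5 | step 5 | (S)-4-benzyl-3-{[(2S,3R,4S)-2-(3,4-dimethoxyphenyl)-4-formyl-4-hydroxyoxolan-3-yl]carbonyl}-1,3-oxazolidin-2-one | COc1ccc([C@H]2OC[C@](O)(C=O)[C@@H]2C(=O)N3[C@@H](Cc4ccccc4)COC3=O)cc1OC
F6 | step 4 | (R)-3-acetyl-4-benzyl-1,3-oxazolidin-2-one | CC(=O)N1[C@H](Cc2ccccc2)COC1=O
F7 | step 4 | (R)-4-benzyl-3-[2-(3-hydroxyoxetan-3-yl)acetyl]-1,3-oxazolidin-2-one | OC1(CC(=O)N2[C@H](Cc3ccccc3)COC2=O)COC1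
F8 | step 4 | (R)-4-benzyl-3-{2-[3-(tert-butyldimethylsilyloxy)oxetan-3-yl]acetyl}-1,3-oxazolidin-2-one | CC(C)(C)[Si](C)(C)OC1(CC(=O)N2[C@H](Cc3ccccc3)COC2=O)COC1
F9 | step 4 | (R)-4-benzyl-3-{2-[3-(tert-butyldimethylsilyloxy)oxetan-3-yl]-3-(3,4-dimethoxyphenyl)-3-oxopropanoyl}-1,3-oxazolidin-2-one, C8 as in 9 | O=C1OC[C@@H](Cc2ccccc2)N1C(=O)[C@H](C(=O)c3ccc(OC)c(OC)c3)C4(O[Si](C)(C)C(C)(C)C)COC4
F10 | step 4 | (R)-4-benzyl-3-{(2R,3S)-2-[3-(tert-butyldimethylsilyloxy)oxetan-3-yl]-3-(3,4-dimethoxyphenyl)-3-hydroxypropanoyl}-1,3-oxazolidin-2-one | O=C1OC[C@@H](Cc2ccccc2)N1C(=O)[C@H]([C@H](O)c3ccc(OC)c(OC)c3)C4(O[Si](C)(C)C(C)(C)C)COC4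
F11 | step 4 | (R)-4-benzyl-3-{[(2S,3R,4R)-4-(tert-butyldimethylsilyloxy)-2-(3,4-dimethoxyphenyl)-4-(hydroxymethyl)oxolan-3-yl]carbonyl}-1,3-oxazolidin-2-one | COc1ccc([C@H]2OC[C@](O[Si](C)(C)C(C)(C)C)(CO)[C@@H]2C(=O)N3[C@H](Cc4ccccc4)COC3=O)cc1OC
F12 | step 4 | (R)-4-benzyl-3-{[(2S,3R,4S)-4-(tert-butyldimethylsilyloxy)-2-(3,4-dimethoxyphenyl)-4-formyloxolan-3-yl]carbonyl}-1,3-oxazolidin-2-one | COc1ccc([C@H]2OC[C@](O[Si](C)(C)C(C)(C)C)(C=O)[C@@H]2C(=O)N3[C@H](Cc4ccccc4)COC3=O)cc1OC
F13 | step 4 | (R)-4-benzyl-3-{[(2S,3R,4S)-4-{[4-(allyloxy)-3-methoxyphenyl](hydroxy)methyl}-4-(tert-butyldimethylsilyloxy)-2-(3,4-dimethoxyphenyl)oxolan-3-yl]carbonyl}-1,3-oxazolidin-2-one, both C7' epimers | COc1ccc([C@H]2OC[C@](O[Si](C)(C)C(C)(C)C)(C(O)c5ccc(OCC=C)c(OC)c5)[C@@H]2C(=O)N3[C@H](Cc4ccccc4)COC3=O)cc1OC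
F14 | step 10 | (S)-4-benzyl-3-{[(2S,3R,4S)-4-[4-(allyloxy)-3-methoxybenzoyl]-4-(tert-butyldimethylsilyloxy)-2-(3,4-dimethoxyphenyl)oxolan-3-yl]carbonyl}-1,3-oxazolidin-2-one | COc1ccc([C@H]2OC[C@](O[Si](C)(C)C(C)(C)C)(C(=O)c5ccc(OCC=C)c(OC)c5)[C@@H]2C(=O)N3[C@@H](Cc4ccccc4)COC3=O)cc1OC
F15 | step 10 | (2S,3R,4S)-4-{(R)-[4-(allyloxy)-3-methoxyphenyl](hydroxy)methyl}-4-(tert-butyldimethylsilyloxy)-2-(3,4-dimethoxyphenyl)-3-(hydroxymethyl)oxolane | COc1ccc([C@H]2OC[C@](O[Si](C)(C)C(C)(C)C)([C@H](O)c3ccc(OCC=C)c(OC)c3)[C@@H]2CO)cc1OC
F16 | step 10 | primary 4-methylbenzenesulfonate of F15 (at the C9 hydroxyl) | COc1ccc([C@H]2OC[C@](O[Si](C)(C)C(C)(C)C)([C@H](O)c3ccc(OCC=C)c(OC)c3)[C@@H]2COS(=O)(=O)c4ccc(C)cc4)cc1OC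
F17 | step 8 | 1-(allyloxy)-4-iodo-2-methoxybenzene | C=CCOc1ccc(I)cc1OC
A1 | alternative 1 | 1-(3,4-dimethoxyphenyl)-4-(4-hydroxy-3-methoxyphenyl)-2,3-bis(hydroxymethyl)butane-1,3,4-triol, C8 and C8' as in the target, benzylic centres undefined | OC[C@@H]([C@](O)(CO)C(O)c1ccc(O)c(OC)c1)C(O)c1ccc(OC)c(OC)c1
A2 | alternative 1 | (1S,2R,5R,6S)-6-(3,4-dimethoxyphenyl)-2-(4-hydroxy-3-methoxyphenyl)-3,7-dioxabicyclo[3.3.0]octan-1-ol (deacetyl target) | COc1cc([C@H]2OC[C@@H]3[C@@H](c4ccc(OC)c(OC)c4)OC[C@]23O)ccc1O
A3 | alternative 2 | (S)-tert-butyl{[5-(3,4-dimethoxyphenyl)-2,5-dihydrofuran-3-yl]oxy}dimethylsilane (ring B silyl enol ether, C8=C8') | COc1ccc([C@H]2OCC(O[Si](C)(C)C(C)(C)C)=C2)cc1OC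
A4 | alternative 2 | [4-(benzyloxy)-3-methoxyphenyl]ketene | COc1cc(C=C=O)ccc1OCc1ccccc1
A5 | alternative 2 | cis-fused 7-[4-(benzyloxy)-3-methoxyphenyl]-1-(tert-butyldimethylsilyloxy)-4-(3,4-dimethoxyphenyl)-3-oxabicyclo[3.2.0]heptan-6-one, aryl at C7' exo | COc1cc([C@H]2C(=O)[C@@H]3[C@@H](c4ccc(OC)c(OC)c4)OC[C@]23O[Si](C)(C)C(C)(C)C)ccc1OCc1ccccc1
A6 | alternative 2 | ring A γ-lactone from oxygen insertion into A5 (C9 carbonyl, oxygen on C7') | COc1cc([C@H]2OC(=O)[C@@H]3[C@@H](c4ccc(OC)c(OC)c4)OC[C@]23O[Si](C)(C)C(C)(C)C)ccc1OCc1ccccc1
A7 | alternative 3 | (4R,5S)-4-({[4-(benzyloxy)-3-methoxyphenyl]methoxy}methyl)-5-(3,4-dimethoxyphenyl)oxolan-3-one | COc1ccc([C@H]2OCC(=O)[C@@H]2COCc2ccc(OCc3ccccc3)c(OC)c2)cc1OC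
A8 | alternative 3 | (1S,2R,5R,6S)-2-[4-(benzyloxy)-3-methoxyphenyl]-6-(3,4-dimethoxyphenyl)-3,7-dioxabicyclo[3.3.0]octan-1-ol | COc1cc([C@H]2OC[C@@H]3[C@@H](c4ccc(OC)c(OC)c4)OC[C@]23O)ccc1OCc1ccccc1
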